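(The readings were generated by integration with made-up constants, and the scatter is random.)

3 questions are put on the flasks dusk and midnight, and we answer them from the runs south-west and north-east.

the same everywhere: left-handed substrate 20 mM; right-handed substrate 20 mM; free catalyst 0.40 mM

|  | partner | remark | time |
|---|---|---|---|
| south-west | 35 mM | run made earlier |  |
| north-east | 69 mM | run made earlier |  |
| dusk | 60.0 mM |  | 50 min |
| midnight | 100 mM |  | 50 min |

| run | time / min | left-handed product / % | right-handed product / % | left-handed substrate / % |
|---|---|---|---|---|
| south-west | 3.00 | 5 | 1 | 40 |
| south-west | 4.00 | 10 | 3 | 44 |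
| south-west | 6.00 | 15 | 0 | 40 |
| south-west | 10.0 | 18 | 0 | 29 |
| south-west | 15.0 | 22 | 1 | 26 |
| south-west | 25.0 | 27 | 0 | 17 |
| south-west | 40.0 | 36 | 2 | 11 |
| north-east | 3.00 | 12 | 0 | 40 |
| north-east | 4.00 | 10 | 2 | 32 |
| north-east | 6.00 | 20 | 3 | 36 |
| north-east | 10.0 | 21 | 2 | 24 |
| north-east | 15.0 | 34 | 1 | 19 |
| north-east | 25.0 | 39 | 0 | 8 |
| north-east | 40.0 | 47 | 3 | 1 |

(scatter of a reading: 2 percentage points)

* which of the two ends with the higher excess of left-handed product over right-handed product in the product ("neither" if they lie within 2 percentage points) (dusk / midnight / neither)
* excess of left-handed product over right-handed product in the product at the end, dusk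
* excess of left-handed product over right-handed product in the product at the end, midnight

- free catalyst is single-handed; left-handed substrate and right-handed substrate are mirror images of each other, charged as a racemate, each of them at the stated concentration
- what was read earlier has a scatter of 2 percentage points, one standard deviation
- an excess is the difference of the two amounts in percent of their sum
- an excess is below zero if the other one leads

We start from the balance of the left-handed substrate, the limiting reagent. It and the left-handed product together make up half of the two substrates charged, and the north-east run reads 48.0% at 40.0 min. With left-handed product at that half and right-handed product at its last north-east reading, 3%, the excess is 88.7%. Lowering left-handed product to its reading, 47%, moves this by 0.68 percentage points, but twice the right-handed product moves it by 10 points, far more. So right-handed product must be known well, and a single reading carries a scatter of 2 points.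

We therefore fit all 14 right-handed readings to one line through the origin, proportional to [partner] as charged and to time. This gives 0.0105 M⁻¹ min⁻¹: the leak, the fraction of the two substrates charged that becomes right-handed product per minute and per molar of partner charged. By our reckoning, with left-handed product taken at that half, dusk reaches 3.14% of right-handed product and an excess of 88.2%, while midnight reaches 5.23% and 81.1%, lower.

The forecast says dusk, with 88% (78% to 95%) for dusk and 81% (66% to 91%) for midnight, because more partner “lets the slow enantiomer keep reacting after the fast one is exhausted”.

The flasks give dusk, with 90.8% for dusk and 84.3% for midnight.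

    partner + catalyst intermediate A → free catalyst + left-handed product (k = 200 M⁻¹ min⁻¹)
    partner + catalyst intermediate B → free catalyst + right-handed product (k = 2.30 M⁻¹ min⁻¹)
    free catalyst → spent catalyst A (k = 0.00850 min⁻¹)
    partner ⇌ dormant form (K = 0.540, k = 0.0120 min⁻¹)
    partner + free catalyst → spent catalyst B (k = 0.270 M⁻¹ min⁻¹)
    free catalyst + right-handed substrate ⇌ catalyst intermediate B (K = 120 M⁻¹, k = 6200 M⁻¹ min⁻¹)
    free catalyst + left-handed substrate ⇌ catalyst intermediate A (K = 160 M⁻¹, k = 1400 M⁻¹ min⁻¹)

Midnight stopped at 30 min is a neighbour flask: the leak gives 3.14% of right-handed product against 2.86% there, and with its 46.1% of left-handed product an excess of 87.2% against 88.3%. In midnight itself, the step to left-handed product had 60% of its turnover up to 50 min behind it by 10.0 min, and left-handed substrate stood at 5.80% at 25.0 min. In midnight, catalyst intermediate B still held 46.4% of the catalyst at 50.0 min, while right-handed product rose from 2.47% at 25.0 min to 4.18%.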